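The seven-membered ring (C1, C5–C10) is closed at C8. C8 is a ketone-level carbon flanked by two methylenes, C7 and C9, and it stands 1,3 to the oxygen on C6; the key step exploits this pattern. A lithiated 2-silyl-1,3-dithiane acts as a twofold C8 nucleophile. It opens a terminal C6–C7 epoxide, silicon then moves from C8 to O6, and the renewed carbanion displaces a C9 chloride. One operation forms C7–C8 and C8–C9, closes the cycloheptane and protects O6. The precursor is a ketal-masked cyclopentanone bearing a 2-chloroethyl arm on quaternary C1 and, trans to it, an oxirane on C5.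

Key step: step 11

Remark on numbering: daucane numbers are used for all compounds. C1 is the quaternary ring-fusion carbon (methyl), C2=C3 the alkene, C4 the carbinol with isopropyl, C5 the ring-fusion CH, C6 the ester carbon, then C7, C8 (OH, methyl), C9 and C10. β is the face of the C1 methyl group. CIP descriptors change along the route only because substituent priorities change.

Assumption: the ligand antipode named in step 2 is taken to give the (1R) enolate; if its sense of induction is the opposite, the mirror-image ligand is used.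

Step 1
Reactants: 1 3-ethoxycyclopent-2-en-1-one
Product: 3 3-allylcyclopent-2-en-1-one, via tertiary carbinol 2 (not isolated)
Conditions: allylMgBr, THF, 0 °C; then 1 M HCl, 0 °C
Reagents that add atoms: allylmagnesium bromide, C=CC[Mg]Br; water, O
Why: Stork–Danheiser enone synthesis: 1,2-addition of the Grignard reagent to the vinylogous ester gives carbinol 2, which loses ethanol on acid treatment with carbonyl transposition; no stereocentre is formed, and cold dilute acid keeps the allyl double bond out of conjugation.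

Step 2
Reactants: 3 3-allylcyclopent-2-en-1-one
Product: 5 triethyl{[(3R)-3-allyl-3-methylcyclopent-1-en-1-yl]oxy}silane, via aluminium enolate 4 (not isolated)
Conditions: Me3Al, Cu(O2CC4H3S) (copper thiophene-2-carboxylate, 2 mol %), N,N-bis[(S)-1-(naphthalen-2-yl)ethyl]dibenzo[d,f][1,3,2]dioxaphosphepin-6-amine (4 mol %), Et2O, −30 °C; then Et3SiOTf, −30 → 0 °C
Reagents that add atoms: trimethylaluminium, C[Al](C)C; triethylsilyl triflate, CC[Si](CC)(CC)OS(=O)(=O)C(F)(F)F
Why: Copper-catalysed asymmetric conjugate addition of a trialkylaluminium to a β-substituted cyclopentenone: the chiral phosphoramidite–copper complex chooses the enone face and sets quaternary C1 as (R), O-silylation of enolate 4 fixes the C4=C5 regiochemistry, and methyl is the group added so that the larger C1 substituent is the future C10 arm, which step 3 needs for facial control.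

Step 3
Reactants: 5 triethyl{[(3R)-3-allyl-3-methylcyclopent-1-en-1-yl]oxy}silane; 6 (tert-butyldimethylsilyloxy)acetaldehyde
Product: 9 anti aldol (2S,3R)-3-allyl-2-[(1R)-2-(tert-butyldimethylsilyloxy)-1-hydroxyethyl]-3-methylcyclopentan-1-one, via lithium enolate 7 (not isolated), via chlorozinc enolate 8 (not isolated)
Conditions: MeLi, THF, 0 °C; ZnCl2, −78 °C; 6, −78 °C; pH 7 buffer
Reagents that add atoms: none
Why: Silyl enol ether cleavage with MeLi, transmetalation to zinc and a closed Zimmerman–Traxler aldol addition: the aldehyde should bond to C5 on the face of the small C1 methyl group, anti to the allyl arm (5S), and the ring-locked (E)-enolate with the aldehyde substituent equatorial should give the anti aldol (6R), while the weakly basic zinc enolate spares the enolisable aldehyde.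

Step 4
Reactants: 9 anti aldol (1R,5S,6R)
Product: 10 O6-triethylsilyl ether of 9 (1R,5S,6R)
Conditions: Et3SiOTf, 2,6-lutidine, CH2Cl2, −78 °C
Reagents that add atoms: triethylsilyl triflate, CC[Si](CC)(CC)OS(=O)(=O)C(F)(F)F
Why: Silylation of a hindered aldol carbinol with a silyl triflate and a hindered pyridine base at low temperature avoids retro-aldol cleavage and β-elimination; O6 must be masked so that it cannot attack activated C9 in step 7.

Step 5
Reactants: 10 O6-triethylsilyl ether (1R,5S,6R)
Product: 11 C4 ethylene ketal of 10, a 1,4-dioxaspiro[4.4]nonane (1R,5S,6R)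
Conditions: TMSOCH2CH2OTMS, TMSOTf (cat.), CH2Cl2, −78 → −20 °C; pyridine quench
Reagents that add atoms: 1,2-bis(trimethylsilyloxy)ethane, C[Si](C)(C)OCCO[Si](C)(C)C
Why: Noyori ketalisation is aprotic and cold, so the hindered C4 ketone is masked without epimerising C5 or expelling the β-silyloxy group, and the ketal removes the C5 acidity that would later open a C6–C7 epoxide by elimination.

Step 6
Reactants: 11 allyl ketal (1R,5S,6R)
Product: 13 primary C9 alcohol with a 2-hydroxyethyl arm on C1 (1R,5S,6R), via aldehyde 12 (not isolated)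
Conditions: O3, CH2Cl2, −78 °C; Me2S; then NaBH4, MeOH, 0 °C
Reagents that add atoms: ozone, [O-][O+]=O
Why: Ozonolysis of the only alkene, reductive work-up and borohydride reduction cut the allyl group down to the C10–C9 hydroxyethyl arm; the silyl ethers and the ketal, which has no acetal C–H bond, are inert to ozone.

Step 7
Reactants: 13 primary C9 alcohol (1R,5S,6R)
Product: 14 primary C9 chloride (1R,5S,6R)
Conditions: PPh3, CCl4, 2,6-lutidine (buffer), CH2Cl2, 0 °C → rt
Reagents that add atoms: tetrachloromethane, ClC(Cl)(Cl)Cl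
Why: Appel reaction: SN2 displacement of the alkoxyphosphonium ion at the unhindered primary C9 under essentially neutral conditions that leave the ketal and silyl ethers intact.

Step 8
Reactants: 14 bis-silyl ether chloride (1R,5S,6R)
Product: 15 C6,C7-diol chloride (1R,5S,6R)
Conditions: HF·pyridine, pyridine, THF, 0 °C → rt
Reagents that add atoms: none
Why: Fluoride-induced cleavage of both silyl ethers with buffered HF, a non-basic medium in which no alkoxide forms that could attack C9–Cl and in which the dioxolane survives.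

Step 9
Reactants: 15 C6,C7-diol chloride (1R,5S,6R)
Product: 17 (6S,7R)-7-(2-chloroethyl)-7-methyl-6-[(2R)-oxiran-2-yl]-1,4-dioxaspiro[4.4]nonane, via primary tosylate 16 (not isolated)
Conditions: TsCl, Et3N, Bu2SnO (cat.), CH2Cl2, 0 °C; then K2CO3, MeOH, 0 °C → rt
Reagents that add atoms: none
Why: Tin-acetal-catalysed selective sulfonylation of the primary hydroxyl followed by base-induced 3-exo-tet Williamson closure; the C6–O bond is never broken, so C6 keeps its configuration, and the tosylate outruns the C9 chloride as leaving group.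

Step 10
Reactants: 18 1,3-dithiane
Product: 20 2-(tert-butyldimethylsilyl)-1,3-dithiane, via 2-lithio-1,3-dithiane 19 (not isolated)
Conditions: n-BuLi, THF, −30 °C; TBSCl, −78 °C → rt
Reagents that add atoms: tert-butyldimethylsilyl chloride, CC(C)(C)[Si](C)(C)Cl
Why: Corey–Seebach lithiation of 1,3-dithiane and C-silylation of the carbanion with the silyl chloride.

Step 11
Reactants: 17 epoxy chloride (1R,5S,6R); 20 2-(tert-butyldimethylsilyl)-1,3-dithiane
Product: 24 trans-fused hydroazulene (1R,5S,6S) carrying the C8 1,3-dithiane the 6α-OTBS group the 1β-methyl group and the C4 ethylene ketal, via lithiated silyl dithiane 21 (not isolated), via C6 lithium alkoxide 22 (not isolated), via C8 carbanion 23 (not isolated)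
Conditions: 20, t-BuLi, Et2O, −78 → −45 °C; 17, Et2O, −78 → −20 °C; then dilution with THF, HMPA, −78 °C → rt (high dilution)
Reagents that add atoms: none
Why: Anion relay (linchpin) coupling: carbanion 21 opens the oxirane of 17 by SN2 attack at the unsubstituted C7 in ether, a medium in which alkoxide 22 keeps silicon on carbon and the primary chloride is untouched. HMPA then triggers the 1,4-Brook rearrangement, moving silicon from C8 to O6 and giving silyl ether carbanion 23. Carbanion 23 displaces chloride at C9 in a 7-exo-tet closure that completes the cycloheptane trans-fused to the cyclopentane. The closest known chemistry is the solvent-gated epoxide opening/Brook shift/alkylation sequence of 2-silyl-1,3-dithianes, also used intramolecularly for carbocycles, together with the cyclisation of 2-(ω-chloroalkyl)-1,3-dithianes to cyclic thioketals of up to seven members. No stereocentre is created: C6 keeps the oxirane configuration because only the C7–O bond breaks, and C1 and C5 are spectators. The order epoxide before chloride rests on the poor leaving group and the ether medium, O6 is silylated before it can attack C9 in a 6-exo ether closure, and high dilution, the quaternary C1 and the trans-1,2 placement of the two arms favour ring closure over intermolecular alkylation.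

Step 12
Reactants: 24 dithiane ketal silyl ether (1R,5S,6S)
Product: 25 C8 ketone (1S,5S,6S) with 6α-OTBS and C4 ketal
Conditions: MeI, CaCO3, MeCN/H2O, 45 °C
Reagents that add atoms: water, O
Why: Alkylative hydrolysis of the dithiane: S-methylation turns sulfur into a leaving group and water delivers the carbonyl oxygen, while the carbonate buffer protects the ketal and silyl ether.

Step 13
Reactants: 25 C8 ketone (1S,5S,6S)
Product: 26 8β-hydroxy-8α-methyl compound (1S,5S,6S,8R)
Conditions: MeMgBr, CeCl3, THF, −78 °C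
Reagents that add atoms: methylmagnesium bromide, C[Mg]Br
Why: 1,2-Addition of a weakly basic organocerium reagent avoids enolisation toward C7 and loss of the β-silyloxy group; in the twist-chair cycloheptanone the axial C1 methyl and C6–H cover the β face of C8, so methyl should enter along the equatorial α trajectory and give the 8β-alcohol (8R).

Step 14
Reactants: 26 ketal alcohol (1S,5S,6S,8R)
Product: 27 C4 ketone (1S,5S,6S,8R)
Conditions: PPTS, acetone/H2O, 45 °C
Reagents that add atoms: water, O
Why: Mild acid-catalysed ketal hydrolysis; pyridinium tosylate is too weak to cleave the hindered secondary silyl ether, ionise the tertiary alcohol or enolise the ketone toward C5 at a relevant rate.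

Step 15
Reactants: 27 C4 ketone (1S,5S,6S,8R)
Product: 29 C2=C3 enone with 8β-OTMS and 6α-OTBS (1S,5S,6S,8R), via bis(trimethylsilyl) enol ether 28 (not isolated)
Conditions: LDA (excess), TMSCl, THF, −78 → 0 °C; solvent switch to MeCN; Pd(OAc)2, rt
Reagents that add atoms: chlorotrimethylsilane, C[Si](C)(C)Cl
Why: Kinetic deprotonation at the unhindered C3 methylene and silylation (the C8 alkoxide is capped as well), then Saegusa–Ito oxidation through an oxa-π-allylpalladium species with β-hydride loss from C2; C1 is quaternary, so C2=C3 is the only ring enone possible, and C5 is never deprotonated.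

Step 16
Reactants: 29 enone (1S,5S,6S,8R)
Product: 30 4β-hydroxy-4α-isopropyl compound (1S,4S,5S,6S,8R)
Conditions: i-PrMgCl, CeCl3, THF, −78 °C
Reagents that add atoms: isopropylmagnesium chloride, CC(C)[Mg]Cl
Why: Organocerium 1,2-addition suppresses reduction, enolisation and conjugate addition; on the flat cyclopentenone the nucleophile should attack C4 anti to the C5–C6 bond, from the α face that carries only C5–H, giving 4β-OH and 4α-isopropyl (4S).

Step 17
Reactants: 30 bis-silyl ether (1S,4S,5S,6S,8R)
Product: 31 dauc-2-ene-4β,6α,8β-triol (1S,4S,5S,6S,8R)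
Conditions: TBAF, THF, rt → 45 °C
Reagents that add atoms: none
Why: Fluoride cleavage of the secondary tert-butyldimethylsilyl ether and the tertiary trimethylsilyl ether; nothing in the molecule is base-sensitive.

Step 18
Reactants: 32 vanillic acid
Product: 34 4-(tert-butyldimethylsilyloxy)-3-methoxybenzoic acid, via bis-silylated vanillate 33 (not isolated)
Conditions: TBSCl, imidazole, DMF, rt; then AcOH/THF/H2O, rt
Reagents that add atoms: tert-butyldimethylsilyl chloride, CC(C)(C)[Si](C)(C)Cl
Why: Exhaustive silylation followed by selective hydrolysis of the far more labile silyl ester; a fluoride-labile phenol mask is chosen because hydrogenolysis would endanger C2=C3 and an aryl acetate could transfer its acyl group.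

Step 19
Reactants: 31 triol (1S,4S,5S,6S,8R); 34 4-(tert-butyldimethylsilyloxy)-3-methoxybenzoic acid
Product: 35 C6 ester of 31 with O-silylated vanillic acid (1S,4S,5S,6S,8R)
Conditions: DCC, DMAP, CH2Cl2, rt
Reagents that add atoms: none
Why: Steglich esterification: the only secondary hydroxyl (C6) is acylated while the tertiary C4 and C8 alcohols are too hindered to react, and no C–O bond at C6 is broken, so the configuration is retained.

Step 20
Reactants: 35 silyl-protected ester (1S,4S,5S,6S,8R)
Product: 36 target CNP0113302.1, 6α-vanilloyloxydauc-2-ene-4β,8β-diol (1S,4S,5S,6S,8R)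
Conditions: TBAF, AcOH, THF, 0 °C
Reagents that add atoms: none
Why: Aryl silyl ethers are cleaved rapidly by buffered fluoride in the cold, leaving the hindered benzoate, the tertiary allylic alcohol and the alkene untouched.

Compound list
1 | 3-ethoxycyclopent-2-en-1-one | CCOC1=CC(=O)CC1 | starting material
2 | 1-allyl-3-ethoxycyclopent-2-en-1-ol (racemic) | C=CCC1(O)C=C(OCC)CC1 | intermediate
3 | 3-allylcyclopent-2-en-1-one | C=CCC1=CC(=O)CC1 | intermediate
4 | dimethylaluminium enolate of (R)-3-allyl-3-methylcyclopentanone (C4=C5) | C=CC[C@@]1(C)CCC(O[Al](C)C)=C1 | intermediate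
5 | triethyl{[(3R)-3-allyl-3-methylcyclopent-1-en-1-yl]oxy}silane | C=CC[C@@]1(C)CCC(O[Si](CC)(CC)CC)=C1 | intermediate
6 | (tert-butyldimethylsilyloxy)acetaldehyde | O=CCO[Si](C)(C)C(C)(C)C | starting material
7 | lithium enolate (1R) | C=CC[C@@]1(C)CCC(O[Li])=C1 | intermediate
8 | chlorozinc enolate (1R) | C=CC[C@@]1(C)CCC(O[Zn]Cl)=C1 | intermediate
9 | (2S,3R)-3-allyl-2-[(1R)-2-(tert-butyldimethylsilyloxy)-1-hydroxyethyl]-3-methylcyclopentan-1-one (side chain cis to methyl, anti aldol) | C=CC[C@@]1(C)CCC(=O)[C@@H]1[C@@H](O)CO[Si](C)(C)C(C)(C)C | intermediate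
10 | O6-triethylsilyl ether of 9 (1R,5S,6R) | C=CC[C@@]1(C)CCC(=O)[C@@H]1[C@@H](O[Si](CC)(CC)CC)CO[Si](C)(C)C(C)(C)C | intermediate
11 | C4 ethylene ketal of 10 (1R,5S,6R) | C=CC[C@@]1(C)CCC2(OCCO2)[C@@H]1[C@@H](O[Si](CC)(CC)CC)CO[Si](C)(C)C(C)(C)C | intermediate
12 | C9 aldehyde (1R,5S,6R) | O=CC[C@@]1(C)CCC2(OCCO2)[C@@H]1[C@@H](O[Si](CC)(CC)CC)CO[Si](C)(C)C(C)(C)C | intermediate
13 | C9 primary alcohol (1R,5S,6R) | OCC[C@@]1(C)CCC2(OCCO2)[C@@H]1[C@@H](O[Si](CC)(CC)CC)CO[Si](C)(C)C(C)(C)C | intermediate
14 | C9 primary chloride (1R,5S,6R) | ClCC[C@@]1(C)CCC2(OCCO2)[C@@H]1[C@@H](O[Si](CC)(CC)CC)CO[Si](C)(C)C(C)(C)C | intermediate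
15 | C6,C7-diol chloride (1R,5S,6R) | ClCC[C@@]1(C)CCC2(OCCO2)[C@@H]1[C@@H](O)CO | intermediate
16 | C7 monotosylate (1R,5S,6R) | ClCC[C@@]1(C)CCC2(OCCO2)[C@@H]1[C@@H](O)COS(=O)(=O)c3ccc(C)cc3 | intermediate
17 | (6S,7R)-7-(2-chloroethyl)-7-methyl-6-[(2R)-oxiran-2-yl]-1,4-dioxaspiro[4.4]nonane | ClCC[C@@]1(C)CCC2(OCCO2)[C@@H]1[C@@H]3CO3 | intermediate
18 | 1,3-dithiane | C1CSCSC1 | starting material
19 | 2-lithio-1,3-dithiane | [Li]C1SCCCS1 | intermediate
20 | 2-(tert-butyldimethylsilyl)-1,3-dithiane | CC(C)(C)[Si](C)(C)C1SCCCS1 | intermediate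
21 | 2-lithio-2-(tert-butyldimethylsilyl)-1,3-dithiane | CC(C)(C)[Si](C)(C)C1([Li])SCCCS1 | intermediate
22 | C6 lithium alkoxide with C8 silyl dithiane (1R,5S,6S) | ClCC[C@@]1(C)CCC2(OCCO2)[C@@H]1[C@@H](O[Li])CC3([Si](C)(C)C(C)(C)C)SCCCS3 | intermediate
23 | C8-lithiated dithiane with 6-OTBS (1R,5S,6S) | ClCC[C@@]1(C)CCC2(OCCO2)[C@@H]1[C@@H](O[Si](C)(C)C(C)(C)C)CC3([Li])SCCCS3 | intermediate
24 | trans-hydroazulene, C8 1,3-dithiane, 6α-OTBS, 1β-methyl, 5α-H, C4 ethylene ketal (1R,5S,6S) | CC(C)(C)[Si](C)(C)O[C@H]1CC2(SCCCS2)CC[C@@]3(C)CCC4(OCCO4)[C@H]13 | intermediate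
25 | C8 ketone, 6α-OTBS, C4 ketal (1S,5S,6S) | CC(C)(C)[Si](C)(C)O[C@H]1CC(=O)CC[C@@]2(C)CCC3(OCCO3)[C@H]12 | intermediate
26 | 8β-hydroxy-8α-methyl ketal (1S,5S,6S,8R) | CC(C)(C)[Si](C)(C)O[C@H]1C[C@](C)(O)CC[C@@]2(C)CCC3(OCCO3)[C@H]12 | intermediate
27 | C4 ketone, 8β-OH, 6α-OTBS (1S,5S,6S,8R) | CC(C)(C)[Si](C)(C)O[C@H]1C[C@](C)(O)CC[C@@]2(C)CCC(=O)[C@H]12 | intermediate
28 | C3=C4 trimethylsilyl enol ether, 8β-OTMS (1S,5S,6S,8R) | CC(C)(C)[Si](C)(C)O[C@H]1C[C@](C)(O[Si](C)(C)C)CC[C@@]2(C)CC=C(O[Si](C)(C)C)[C@H]12 | intermediate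
29 | C2=C3 enone, 8β-OTMS, 6α-OTBS (1S,5S,6S,8R) | CC(C)(C)[Si](C)(C)O[C@H]1C[C@](C)(O[Si](C)(C)C)CC[C@@]2(C)C=CC(=O)[C@H]12 | intermediate
30 | 4β-hydroxy-4α-isopropyl compound, 8β-OTMS, 6α-OTBS (1S,4S,5S,6S,8R) | CC(C)(C)[Si](C)(C)O[C@H]1C[C@](C)(O[Si](C)(C)C)CC[C@@]2(C)C=C[C@@](O)(C(C)C)[C@H]12 | intermediate
31 | dauc-2-ene-4β,6α,8β-triol (1S,4S,5S,6S,8R) | O[C@H]1C[C@](C)(O)CC[C@@]2(C)C=C[C@@](O)(C(C)C)[C@H]12 | intermediate
32 | vanillic acid | COc1cc(C(=O)O)ccc1O | starting material
33 | tert-butyldimethylsilyl 4-(tert-butyldimethylsilyloxy)-3-methoxybenzoate | COc1cc(C(=O)O[Si](C)(C)C(C)(C)C)ccc1O[Si](C)(C)C(C)(C)C | intermediate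
34 | 4-(tert-butyldimethylsilyloxy)-3-methoxybenzoic acid | COc1cc(C(=O)O)ccc1O[Si](C)(C)C(C)(C)C | intermediate
35 | 6α-[4-(tert-butyldimethylsilyloxy)-3-methoxybenzoyloxy]dauc-2-ene-4β,8β-diol (1S,4S,5S,6S,8R) | COc1cc(C(=O)O[C@H]2C[C@](C)(O)CC[C@@]3(C)C=C[C@@](O)(C(C)C)[C@H]23)ccc1O[Si](C)(C)C(C)(C)C | intermediate
36 | CNP0113302.1, 6α-vanilloyloxydauc-2-ene-4β,8β-diol (1S,4S,5S,6S,8R) | COc1cc(C(=O)O[C@H]2C[C@](C)(O)CC[C@@]3(C)C=C[C@@](O)(C(C)C)[C@H]23)ccc1O | target

Total step count: 20. Longest linear sequence: 18 (steps 1–9, 11–17, 19 and 20).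

Steps most likely to fail

**Step 11.** The relay may stall through incomplete silyl migration. The slow seven-ring closure may also lose to intermolecular alkylation or protonation of the relayed carbanion. The fallback gives up the relay and runs the three events as separate operations. It sets out from 17 and 18 and returns at 24.
- 2-Lithio-1,3-dithiane 19 (from 18, n-BuLi) opens 17 at C7 in THF at −30 °C and gives the C6 alcohol with a C8–H dithiane F1.
- TBSOTf/2,6-lutidine converts it into the O6 silyl ether F2.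
- n-BuLi in THF/HMPA under high dilution deprotonates C8, and the classical Corey–Seebach cyclisation onto the C9 chloride gives 24.

**Step 3.** Anti/syn control at C6 may erode in the aldol addition; C5 epimers, if formed, are removed by chromatography at 9. The fallback replaces substrate control at C6 by reagent control. It sets out from 5 and 6 and returns at 11.
- The C6-epimeric aldol F3 is silylated as in step 4 to its triethylsilyl ether F4.
- Ketalisation as in step 5 gives the epimeric ketal F5.
- PPTS in MeOH at 0 °C removes only the triethylsilyl group and gives the (6S)-carbinol F6.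
- Dess–Martin periodinane gives the C6 ketone F7.
- CBS reduction with (R)-2-methyl-CBS-oxazaborolidine and catecholborane, which spares the allyl group, treats the cyclopentyl residue as the large substituent and gives the (6R)-carbinol F8.
- Et3SiOTf/2,6-lutidine then gives 11.

**Step 13.** Facial selectivity of the methyl addition at C8 may be poor or inverted. The fallback brings carbon first and oxygen second, so that the same steric bias leads to the opposite C8 configuration. It sets out from 25 and returns at 26.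
- Wittig methylenation (Ph3P=CH2, THF) gives the 8-methylene compound F9.
- Epoxidation with mCPBA/NaHCO3, from the face that the methyl nucleophile had preferred, gives the spiro-epoxide with β oxygen F10.
- LiEt3BH opens it at the CH2 terminus and gives 26.

Further compounds
F1 | step 11 | C6 alcohol with C8–H 1,3-dithiane, C9 chloride, C4 ketal (1R,5S,6S) | ClCC[C@@]1(C)CCC2(OCCO2)[C@@H]1[C@@H](O)CC3SCCCS3
F2 | step 11 | O6 tert-butyldimethylsilyl ether of F1 (1R,5S,6S) | ClCC[C@@]1(C)CCC2(OCCO2)[C@@H]1[C@@H](O[Si](C)(C)C(C)(C)C)CC3SCCCS3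
F3 | step 3 | C6-epimeric (syn) aldol (1R,5S,6S) | C=CC[C@@]1(C)CCC(=O)[C@@H]1[C@H](O)CO[Si](C)(C)C(C)(C)C
F4 | step 3 | O6 triethylsilyl ether of F3 (1R,5S,6S) | C=CC[C@@]1(C)CCC(=O)[C@@H]1[C@H](O[Si](CC)(CC)CC)CO[Si](C)(C)C(C)(C)C
F5 | step 3 | C4 ethylene ketal of F4 (1R,5S,6S) | C=CC[C@@]1(C)CCC2(OCCO2)[C@@H]1[C@H](O[Si](CC)(CC)CC)CO[Si](C)(C)C(C)(C)C
F6 | step 3 | (6S)-carbinol, C4 ketal, C7 OTBS (1R,5S,6S) | C=CC[C@@]1(C)CCC2(OCCO2)[C@@H]1[C@H](O)CO[Si](C)(C)C(C)(C)C
F7 | step 3 | C6 ketone, C4 ketal, C7 OTBS (1R,5S) | C=CC[C@@]1(C)CCC2(OCCO2)[C@@H]1C(=O)CO[Si](C)(C)C(C)(C)C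
F8 | step 3 | (6R)-carbinol, C4 ketal, C7 OTBS (1R,5S,6R) | C=CC[C@@]1(C)CCC2(OCCO2)[C@@H]1[C@@H](O)CO[Si](C)(C)C(C)(C)C
F9 | step 13 | 8-methylene compound, 6α-OTBS, C4 ketal (1S,5S,6S) | CC(C)(C)[Si](C)(C)O[C@H]1CC(=C)CC[C@@]2(C)CCC3(OCCO3)[C@H]12
F10 | step 13 | C8 spiro-epoxide with β oxygen, 6α-OTBS, C4 ketal (1S,5S,6S,8R) | CC(C)(C)[Si](C)(C)O[C@H]1C[C@@]4(CO4)CC[C@@]2(C)CCC3(OCCO3)[C@H]12
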